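**Plan**

- Retrosynthesis: the caffeate C–O bond at O5 is cut first, then the C3–C4 bond of the cyclohexane, which opens the ring to an acyclic 1,6-dialdehyde (C3 and C4 as CHO). The aldehydes go back to terminal alkenes, the C4–C5 bond to an alkynylation of an acyl chloride, and the C1–C2 bond to an allylation.
- Enabling feature: the single carbocycle carries a cis-diol at C3/C4 directly beside the oxygen-bearing C5. Two adjacent carbinol carbons flanked by an alkoxy stereocentre are what a reductive coupling of two aldehyde carbons produces.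
- Forward: C1, C6, C5 and the carboxyl come from (S)-malic acid. C2/C3 are added by allylation at C1 and C4 by alkynylation of the C5 acyl carbon. The chain is trimmed to the dialdehyde, the only ring is closed by joining C3 to C4, and the caffeoyl group is attached last.
- Stereochemistry: C1 by self-regeneration of the malic acid stereocentre (alkylation with retention). C5 by catalyst-controlled transfer hydrogenation of an ynone. C3 and C4 in the ring closure (cis through a samarium-bridged diketyl, anti to the C5 silyloxy group).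
- Endgame: diol acetonide, desilylation, esterification of O5 with di-O-acetylcaffeic acid, acidic unmasking.

Key step: step 11

Remark: locants follow the SMILES with C1 = C(OMe)(CO2H), C3/C4 = the free cis-diol and C5 = the caffeate-bearing carbon, whose oxygen is trans to O4 (the chlorogenic acid pattern).

**Route**

Step 1
Reactants: 1 (S)-malic acid; 2 pivalaldehyde
Product: 3 [(2S,4S)-2-tert-butyl-5-oxo-1,3-dioxolan-4-yl]acetic acid (cis-dioxolanone)
Conditions: p-TsOH (cat.), H2SO4 (cat.), pentane, reflux, Dean–Stark; recrystallisation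
Reagents that add atoms: none
Why: Acid-catalysed acetalisation of the α-hydroxy acid unit (Seebach dioxolanone formation) should close the five-membered ring in preference to the six-membered alternative, and thermodynamic control plus crystallisation should give the cis acetal, whose new acetal carbon stores the configuration of the untouched malic acid stereocentre.

Step 2
Reactants: 3 [(2S,4S)-2-tert-butyl-5-oxo-1,3-dioxolan-4-yl]acetic acid; 4 allyl bromide
Product: 5 [(2S,4S)-2-tert-butyl-5-oxo-4-(prop-2-en-1-yl)-1,3-dioxolan-4-yl]acetic acid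
Conditions: LiN(SiMe3)2 (2.2 equiv), THF, −78 °C; then 4, −78 to −30 °C; 1 M HCl quench
Reagents that add atoms: none
Why: In this self-regeneration of a stereocentre (Seebach alkylation), the dianion is planar at the former carbinol carbon and the allyl halide should enter anti to the tert-butyl group, on the face the hydrogen occupied, so the quaternary carbon (future C1) is formed with overall retention.

Step 3
Reactants: 5 [(2S,4S)-2-tert-butyl-5-oxo-4-(prop-2-en-1-yl)-1,3-dioxolan-4-yl]acetic acid; 6 (trimethylsilyl)acetylene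
Product: 8 (2S,5S)-2-tert-butyl-5-[2-oxo-4-(trimethylsilyl)but-3-yn-1-yl]-5-(prop-2-en-1-yl)-1,3-dioxolan-4-one, via acid chloride 7 (not isolated)
Conditions: (COCl)2, DMF (cat.), CH2Cl2, 0 °C to rt, evaporate; then 6, PdCl2(PPh3)2 (cat.), CuI (cat.), Et3N (1.05 equiv), THF, rt
Reagents that add atoms: none
Why: An acyl Sonogashira coupling should form the C5–C4 bond under near-neutral conditions that leave the hindered dioxolanone carbonyl and the allyl group alone, and no stereocentre is involved.

Step 4
Reactants: 8 (2S,5S)-2-tert-butyl-5-[2-oxo-4-(trimethylsilyl)but-3-yn-1-yl]-5-(prop-2-en-1-yl)-1,3-dioxolan-4-one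
Product: 9 (2S,5S)-2-tert-butyl-5-[(2R)-2-hydroxy-4-(trimethylsilyl)but-3-yn-1-yl]-5-(prop-2-en-1-yl)-1,3-dioxolan-4-one
Conditions: Ru[(R,R)-TsNCH(Ph)CH(Ph)NH](p-cymene) (cat.), i-PrOH, rt
Reagents that add atoms: none
Why: Noyori–Ikariya asymmetric transfer hydrogenation of alkynyl ketones is catalyst-controlled and largely indifferent to the alkyl residue, and since the (S,S)-catalyst gives (S)-carbinols from simple alkyl alkynyl ketones, the (R,R)-complex should give the (R)-propargylic alcohol (future C5) without touching alkyne, alkene or acylal.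

Step 5
Reactants: 9 (2S,5S)-2-tert-butyl-5-[(2R)-2-hydroxy-4-(trimethylsilyl)but-3-yn-1-yl]-5-(prop-2-en-1-yl)-1,3-dioxolan-4-one
Product: 10 (2S,5S)-2-tert-butyl-5-[(2R)-2-(tert-butyldimethylsilyloxy)-4-(trimethylsilyl)but-3-yn-1-yl]-5-(prop-2-en-1-yl)-1,3-dioxolan-4-one
Conditions: TBSOTf, 2,6-lutidine, CH2Cl2, −78 °C
Reagents that add atoms: tert-butyldimethylsilyl triflate, CC(C)(C)[Si](C)(C)OS(=O)(=O)C(F)(F)F
Why: Fast low-temperature silylation with the silyl triflate should cap the γ-hydroxyl before it can attack the dioxolanone carbonyl, and the C–O bond of the new stereocentre is not broken.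

Step 6
Reactants: 10 (2S,5S)-2-tert-butyl-5-[(2R)-2-(tert-butyldimethylsilyloxy)-4-(trimethylsilyl)but-3-yn-1-yl]-5-(prop-2-en-1-yl)-1,3-dioxolan-4-one
Product: 12 (2S,4R)-4-(tert-butyldimethylsilyloxy)-2-hydroxy-2-(prop-2-en-1-yl)hex-5-ynoic acid, via terminal-alkyne dioxolanone 11 (not isolated)
Conditions: LiOH (aq), THF/MeOH, 0 °C to rt; then 1 M HCl to pH 3, 0 °C
Reagents that add atoms: lithium hydroxide, [Li+].[OH-]
Why: Hydroxide should first cleave the alkynyl C–Si bond (protiodesilylation) and then saponify the hindered dioxolanone with release of pivalaldehyde, while the quaternary centre (no α-hydrogen) and the secondary TBS ether tolerate the base.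

Step 7
Reactants: 12 (2S,4R)-4-(tert-butyldimethylsilyloxy)-2-hydroxy-2-(prop-2-en-1-yl)hex-5-ynoic acid
Product: 13 tert-butyl (2S,4R)-4-(tert-butyldimethylsilyloxy)-2-hydroxy-2-(prop-2-en-1-yl)hex-5-ynoate
Conditions: O-tert-butyl-N,N'-diisopropylisourea, CH2Cl2, rt
Reagents that add atoms: O-tert-butyl-N,N'-diisopropylisourea, CC(C)N=C(OC(C)(C)C)NC(C)C
Why: In this O-alkylisourea esterification the acid protonates the reagent and the carboxylate captures the tert-butyl group under neutral conditions, which spares the tertiary alcohol, silyl ether and alkyne and installs an ester that survives base, ozone and SmI2 and is removed by acid at the end.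

Step 8
Reactants: 13 tert-butyl (2S,4R)-4-(tert-butyldimethylsilyloxy)-2-hydroxy-2-(prop-2-en-1-yl)hex-5-ynoate
Product: 14 tert-butyl (2S,4R)-4-(tert-butyldimethylsilyloxy)-2-hydroxy-2-(prop-2-en-1-yl)hex-5-enoate
Conditions: H2 (1 atm), Pd/CaCO3 poisoned with Pb(OAc)2 (Lindlar catalyst), quinoline, EtOAc, rt, stopped after one equivalent of H2
Reagents that add atoms: none
Why: Lindlar semihydrogenation should reduce the terminal alkyne to the vinyl group much faster than the isolated allyl alkene is hydrogenated on the poisoned catalyst.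

Step 9
Reactants: 14 tert-butyl (2S,4R)-4-(tert-butyldimethylsilyloxy)-2-hydroxy-2-(prop-2-en-1-yl)hex-5-enoate
Product: 15 tert-butyl (2S,4R)-4-(tert-butyldimethylsilyloxy)-2-methoxy-2-(prop-2-en-1-yl)hex-5-enoate
Conditions: NaH, MeI, DMF, 0 °C
Reagents that add atoms: iodomethane, CI
Why: Williamson etherification of the sodium alkoxide of a tertiary α-hydroxy ester should proceed cleanly because there is no α-hydrogen, no second free hydroxyl and no terminal alkyne, and a silyl shift onto the more hindered tertiary oxygen is uphill and slow at 0 °C.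

Step 10
Reactants: 15 tert-butyl (2S,4R)-4-(tert-butyldimethylsilyloxy)-2-methoxy-2-(prop-2-en-1-yl)hex-5-enoate
Product: 17 tert-butyl (2R,4R)-4-(tert-butyldimethylsilyloxy)-2-methoxy-5-oxo-2-(2-oxoethyl)pentanoate, via bis-ozonide 16 (not isolated)
Conditions: O3, CH2Cl2, −78 °C; then PPh3, −78 °C to rt; short silica plug, used at once
Reagents that add atoms: ozone, [O-][O+]=O
Why: Criegee ozonolysis of both terminal alkenes followed by neutral phosphine reduction should unmask the C3 and C4 aldehydes in one operation without epimerising the α-silyloxy carbon or eliminating the β-methoxy group.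

Step 11
Reactants: 17 tert-butyl (2R,4R)-4-(tert-butyldimethylsilyloxy)-2-methoxy-5-oxo-2-(2-oxoethyl)pentanoate
Product: 18 tert-butyl (1S,3R,4R,5R)-5-(tert-butyldimethylsilyloxy)-3,4-dihydroxy-1-methoxycyclohexane-1-carboxylate
Conditions: SmI2 (0.1 M in THF, 2.5 equiv), t-BuOH (3 equiv), THF, −78 °C to rt, slow addition of 17 at high dilution
Reagents that add atoms: none
Why: SmI2 (divalent samarium) transfers one electron to each aldehyde, the two ketyl oxygens are held on trivalent samarium, the C3 and C4 carbons join, and t-BuOH protonates the diolate. The closest known reaction type is the SmI2-mediated intramolecular pinacol coupling of α-alkoxy-substituted 1,6-dialdehydes, which gives cis-cyclohexane-1,2-diols. The cyclohexane closes in a 6-exo-trig mode, the C3 ketyl carbon adding to the exocyclic C4 carbonyl. C3 and C4 are set cis because both oxygens are bridged by samarium in the closing transition state, and C4 is set trans to C5 because the ketyl oxygen avoids the dipole and bulk of the adjacent OTBS group, which also fixes C3 relative to the pre-set C1. The required chair places CO2t-Bu and OTBS equatorial and only OMe and one samarium-bound oxygen axial, so the C1 centre should reinforce the C5 bias. The step needs aldehyde reduction to win over reduction of the α-methoxy ester and over loss of silyloxide, which −78 °C without HMPA should secure, and cyclisation to win over intermolecular coupling, which slow addition at high dilution should secure.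

Step 12
Reactants: 18 tert-butyl (1S,3R,4R,5R)-5-(tert-butyldimethylsilyloxy)-3,4-dihydroxy-1-methoxycyclohexane-1-carboxylate
Product: 19 tert-butyl (1S,3R,4R,5R)-5-(tert-butyldimethylsilyloxy)-3,4-(isopropylidenedioxy)-1-methoxycyclohexane-1-carboxylate
Conditions: 2,2-dimethoxypropane, PPTS (cat.), CH2Cl2, rt
Reagents that add atoms: 2,2-dimethoxypropane, COC(C)(C)OC
Why: Acid-catalysed transketalisation should convert the cis-1,2-diol into the cis-fused dioxolane under conditions mild enough for the TBS ether and the tert-butyl ester.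

Step 13
Reactants: 19 tert-butyl (1S,3R,4R,5R)-5-(tert-butyldimethylsilyloxy)-3,4-(isopropylidenedioxy)-1-methoxycyclohexane-1-carboxylate
Product: 20 tert-butyl (1R,3R,4S,5R)-5-hydroxy-3,4-(isopropylidenedioxy)-1-methoxycyclohexane-1-carboxylate
Conditions: Bu4NF, AcOH (1:1), THF, 0 °C to rt
Reagents that add atoms: none
Why: Fluoride-driven desilylation should free O5 while the acetic acid buffer keeps the C5 oxygen protonated so that it does not attack the cis C1 ester to form the bridged lactone (the descriptors at C1 and C4 change only through ligand priorities).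

Step 14
Reactants: 21 caffeic acid
Product: 22 (2E)-3-(3,4-diacetoxyphenyl)prop-2-enoic acid (3,4-di-O-acetylcaffeic acid)
Conditions: Ac2O, pyridine, DMAP (cat.), rt; aq. HCl work-up
Reagents that add atoms: acetic anhydride, CC(=O)OC(C)=O
Why: Nucleophile-catalysed acetylation should cap both phenols so the catechol cannot compete as a nucleophile in the esterification, and the E-alkene is unaffected.

Step 15
Reactants: 20 tert-butyl (1R,3R,4S,5R)-5-hydroxy-3,4-(isopropylidenedioxy)-1-methoxycyclohexane-1-carboxylate; 22 3,4-di-O-acetylcaffeic acid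
Product: 23 tert-butyl (1S,3R,4R,5R)-5-{[(2E)-3-(3,4-diacetoxyphenyl)prop-2-enoyl]oxy}-3,4-(isopropylidenedioxy)-1-methoxycyclohexane-1-carboxylate
Conditions: DCC, DMAP (cat.), CH2Cl2, 0 °C to rt
Reagents that add atoms: none
Why: Steglich esterification should acylate the only free hydroxyl through the acylpyridinium ion, with the C5–O bond left intact so that configuration is retained.

Step 16
Reactants: 23 tert-butyl (1S,3R,4R,5R)-5-{[(2E)-3-(3,4-diacetoxyphenyl)prop-2-enoyl]oxy}-3,4-(isopropylidenedioxy)-1-methoxycyclohexane-1-carboxylate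
Product: 25 (1S,3R,4R,5R)-5-{[(2E)-3-(3,4-dihydroxyphenyl)prop-2-enoyl]oxy}-3,4-dihydroxy-1-methoxycyclohexane-1-carboxylic acid (the target), via diacetate acid 24 (not isolated)
Conditions: TFA/CH2Cl2/H2O, 0 °C to rt; evaporate; then 2 M aq. HCl/THF, rt
Reagents that add atoms: none
Why: Acidolysis should cleave the tert-butyl ester by alkyl–oxygen fission and hydrolyse the acetonide, and dilute acid should then hydrolyse the two aryl acetates, which are far more labile than the alkyl cinnamate, while acidic medium suppresses the acyl migration and ester cleavage that base would cause.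

**Compound list**

1 | (S)-malic acid | O[C@@H](CC(=O)O)C(=O)O | starting material
2 | pivalaldehyde | CC(C)(C)C=O | starting material
3 | [(2S,4S)-2-tert-butyl-5-oxo-1,3-dioxolan-4-yl]acetic acid | CC(C)(C)[C@H]1O[C@@H](CC(=O)O)C(=O)O1 | intermediate
4 | allyl bromide | C=CCBr | starting material
5 | [(2S,4S)-2-tert-butyl-5-oxo-4-(prop-2-en-1-yl)-1,3-dioxolan-4-yl]acetic acid | CC(C)(C)[C@H]1O[C@@](CC=C)(CC(=O)O)C(=O)O1 | intermediate
6 | (trimethylsilyl)acetylene | C#C[Si](C)(C)C | starting material
7 | [(2S,4S)-2-tert-butyl-5-oxo-4-(prop-2-en-1-yl)-1,3-dioxolan-4-yl]acetyl chloride | CC(C)(C)[C@H]1O[C@@](CC=C)(CC(=O)Cl)C(=O)O1 | intermediate, not isolated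
8 | (2S,5S)-2-tert-butyl-5-[2-oxo-4-(trimethylsilyl)but-3-yn-1-yl]-5-(prop-2-en-1-yl)-1,3-dioxolan-4-one | CC(C)(C)[C@H]1O[C@@](CC=C)(CC(=O)C#C[Si](C)(C)C)C(=O)O1 | intermediate
9 | (2S,5S)-2-tert-butyl-5-[(2R)-2-hydroxy-4-(trimethylsilyl)but-3-yn-1-yl]-5-(prop-2-en-1-yl)-1,3-dioxolan-4-one | CC(C)(C)[C@H]1O[C@@](CC=C)(C[C@@H](O)C#C[Si](C)(C)C)C(=O)O1 | intermediate
10 | (2S,5S)-2-tert-butyl-5-[(2R)-2-(tert-butyldimethylsilyloxy)-4-(trimethylsilyl)but-3-yn-1-yl]-5-(prop-2-en-1-yl)-1,3-dioxolan-4-one | CC(C)(C)[C@H]1O[C@@](CC=C)(C[C@@H](O[Si](C)(C)C(C)(C)C)C#C[Si](C)(C)C)C(=O)O1 | intermediate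
11 | (2S,5S)-2-tert-butyl-5-[(2R)-2-(tert-butyldimethylsilyloxy)but-3-yn-1-yl]-5-(prop-2-en-1-yl)-1,3-dioxolan-4-one | CC(C)(C)[C@H]1O[C@@](CC=C)(C[C@@H](O[Si](C)(C)C(C)(C)C)C#C)C(=O)O1 | intermediate, not isolated
12 | (2S,4R)-4-(tert-butyldimethylsilyloxy)-2-hydroxy-2-(prop-2-en-1-yl)hex-5-ynoic acid | O[C@](CC=C)(C(=O)O)C[C@@H](O[Si](C)(C)C(C)(C)C)C#C | intermediate
13 | tert-butyl (2S,4R)-4-(tert-butyldimethylsilyloxy)-2-hydroxy-2-(prop-2-en-1-yl)hex-5-ynoate | O[C@](CC=C)(C(=O)OC(C)(C)C)C[C@@H](O[Si](C)(C)C(C)(C)C)C#C | intermediate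
14 | tert-butyl (2S,4R)-4-(tert-butyldimethylsilyloxy)-2-hydroxy-2-(prop-2-en-1-yl)hex-5-enoate | O[C@](CC=C)(C(=O)OC(C)(C)C)C[C@@H](O[Si](C)(C)C(C)(C)C)C=C | intermediate
15 | tert-butyl (2S,4R)-4-(tert-butyldimethylsilyloxy)-2-methoxy-2-(prop-2-en-1-yl)hex-5-enoate | CO[C@](CC=C)(C(=O)OC(C)(C)C)C[C@@H](O[Si](C)(C)C(C)(C)C)C=C | intermediate
16 | tert-butyl (2R,4R)-4-(tert-butyldimethylsilyloxy)-2-methoxy-4-(1,2,4-trioxolan-3-yl)-2-[(1,2,4-trioxolan-3-yl)methyl]butanoate (bis-ozonide, epimers at the trioxolane carbons) | CO[C@](CC1OCOO1)(C(=O)OC(C)(C)C)C[C@@H](O[Si](C)(C)C(C)(C)C)C1OCOO1 | intermediate, not isolated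
17 | tert-butyl (2R,4R)-4-(tert-butyldimethylsilyloxy)-2-methoxy-5-oxo-2-(2-oxoethyl)pentanoate | CO[C@](CC=O)(C(=O)OC(C)(C)C)C[C@@H](O[Si](C)(C)C(C)(C)C)C=O | intermediate
18 | tert-butyl (1S,3R,4R,5R)-5-(tert-butyldimethylsilyloxy)-3,4-dihydroxy-1-methoxycyclohexane-1-carboxylate | CO[C@@]1(C(=O)OC(C)(C)C)C[C@@H](O)[C@@H](O)[C@H](O[Si](C)(C)C(C)(C)C)C1 | intermediate
19 | tert-butyl (1S,3R,4R,5R)-5-(tert-butyldimethylsilyloxy)-3,4-(isopropylidenedioxy)-1-methoxycyclohexane-1-carboxylate | CO[C@@]1(C(=O)OC(C)(C)C)C[C@H]2OC(C)(C)O[C@H]2[C@H](O[Si](C)(C)C(C)(C)C)C1 | intermediate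
20 | tert-butyl (1R,3R,4S,5R)-5-hydroxy-3,4-(isopropylidenedioxy)-1-methoxycyclohexane-1-carboxylate | CO[C@@]1(C(=O)OC(C)(C)C)C[C@H]2OC(C)(C)O[C@H]2[C@H](O)C1 | intermediate
21 | caffeic acid | O=C(O)/C=C/c1ccc(O)c(O)c1 | starting material
22 | (2E)-3-(3,4-diacetoxyphenyl)prop-2-enoic acid | CC(=O)Oc1ccc(/C=C/C(=O)O)cc1OC(C)=O | intermediate
23 | tert-butyl (1S,3R,4R,5R)-5-{[(2E)-3-(3,4-diacetoxyphenyl)prop-2-enoyl]oxy}-3,4-(isopropylidenedioxy)-1-methoxycyclohexane-1-carboxylate | CO[C@@]1(C(=O)OC(C)(C)C)C[C@H]2OC(C)(C)O[C@H]2[C@H](OC(=O)/C=C/c3ccc(OC(C)=O)c(OC(C)=O)c3)C1 | intermediate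
24 | (1S,3R,4R,5R)-5-{[(2E)-3-(3,4-diacetoxyphenyl)prop-2-enoyl]oxy}-3,4-dihydroxy-1-methoxycyclohexane-1-carboxylic acid | CO[C@@]1(C(=O)O)C[C@@H](O)[C@@H](O)[C@H](OC(=O)/C=C/c2ccc(OC(C)=O)c(OC(C)=O)c2)C1 | intermediate, not isolated
25 | (1S,3R,4R,5R)-5-{[(2E)-3-(3,4-dihydroxyphenyl)prop-2-enoyl]oxy}-3,4-dihydroxy-1-methoxycyclohexane-1-carboxylic acid | CO[C@@]1(C(=O)O)C[C@@H](O)[C@@H](O)[C@H](OC(=O)/C=C/c2ccc(O)c(O)c2)C1 | target

**Step count and risks**

Total steps: 16. Longest linear sequence: 15 (steps 1–13, 15 and 16, from (S)-malic acid).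

Steps most likely to fail:

Step 11. The ketyl coupling may show poor facial selectivity (trans-diol or the all-cis isomer), or the silyloxy group next to the C4 ketyl may be lost reductively. The fallback sets out from diene 15 and closes the same C3–C4 connection as an alkene. Ring-closing metathesis with the second-generation Grubbs catalyst RuCl2(=CHPh)(PCy3)(H2IMes) in CH2Cl2 at 40 °C should give tert-butyl (1S,5R)-5-(tert-butyldimethylsilyloxy)-1-methoxycyclohex-3-ene-1-carboxylate F1 with loss of ethene. Catalytic OsO4 with N-methylmorpholine N-oxide in acetone/water should then add both hydroxyls to the face opposite the allylic silyloxy group and the C1 ester. This gives the cis-3,4-diol trans to O5 and rejoins the route at 18.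

Step 3. The amine base may convert acid chloride 7 into a ketene, which would dimerise instead of coupling, and the product ynone may suffer conjugate addition. The fallback sets out from acid 5 and transfers the acyl group through an amide. EDC, N,O-dimethylhydroxylamine hydrochloride and N-methylmorpholine in CH2Cl2 should give 2-[(2S,4S)-2-tert-butyl-5-oxo-4-(prop-2-en-1-yl)-1,3-dioxolan-4-yl]-N-methoxy-N-methylacetamide F2. Lithium (trimethylsilyl)acetylide (from 6 and n-BuLi) in THF at −78 °C should add once, because the chelated tetrahedral adduct persists until the acidic quench and the hindered ring carbonyl is spared at this temperature. This comes back to the route at ynone 8.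

Step 16. Hydrolysis of the aryl acetates in dilute acid is slow, and over that time the caffeoyl group may migrate to O4 or be hydrolysed. The fallback sets out from alcohol 20 and builds the caffeoyl unit on the ring without phenol protection. Heating with Meldrum's acid in toluene at 90 °C should give the hydrogen malonate tert-butyl (1S,3R,4R,5R)-5-[(carboxyacetyl)oxy]-3,4-(isopropylidenedioxy)-1-methoxycyclohexane-1-carboxylate F3. Knoevenagel–Doebner condensation with 3,4-dihydroxybenzaldehyde (pyridine, catalytic piperidine, rt to 40 °C) should give, with loss of CO2, the E-configured tert-butyl (1S,3R,4R,5R)-5-{[(2E)-3-(3,4-dihydroxyphenyl)prop-2-enoyl]oxy}-3,4-(isopropylidenedioxy)-1-methoxycyclohexane-1-carboxylate F4. A single treatment with TFA/water should then remove the tert-butyl ester and the acetonide and arrive at 25.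

**Further compounds**

F1 | step 11 | tert-butyl (1S,5R)-5-(tert-butyldimethylsilyloxy)-1-methoxycyclohex-3-ene-1-carboxylate | CO[C@@]1(C(=O)OC(C)(C)C)CC=C[C@H](O[Si](C)(C)C(C)(C)C)C1
F2 | step 3 | 2-[(2S,4S)-2-tert-butyl-5-oxo-4-(prop-2-en-1-yl)-1,3-dioxolan-4-yl]-N-methoxy-N-methylacetamide | CC(C)(C)[C@H]1O[C@@](CC=C)(CC(=O)N(C)OC)C(=O)O1
F3 | step 16 | tert-butyl (1S,3R,4R,5R)-5-[(carboxyacetyl)oxy]-3,4-(isopropylidenedioxy)-1-methoxycyclohexane-1-carboxylate | CO[C@@]1(C(=O)OC(C)(C)C)C[C@H]2OC(C)(C)O[C@H]2[C@H](OC(=O)CC(=O)O)C1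
F4 | step 16 | tert-butyl (1S,3R,4R,5R)-5-{[(2E)-3-(3,4-dihydroxyphenyl)prop-2-enoyl]oxy}-3,4-(isopropylidenedioxy)-1-methoxycyclohexane-1-carboxylate | CO[C@@]1(C(=O)OC(C)(C)C)C[C@H]2OC(C)(C)O[C@H]2[C@H](OC(=O)/C=C/c3ccc(O)c(O)c3)C1
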